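Numbering the cyclohexane from the side-chain carbon (C1; C2 = CHMe, C3/C5 = methyl carbinols, C4/C6 = acetoxy carbons), the ring is cut on both sides of the cis-dioxygenated C3–C4 pair. C2–C1–C6–C5, whose ends both carry methyl, is the diene of a 3,6-dimethyl-2-pyrone-4-carboxylate; C3–C4 is a lactic-acid-derived chiral 4-methyl-1,3-dioxole. An inverse-demand Diels–Alder/CO2-extrusion cascade joins them, creating the quaternary C3 carbinol and the C3/C4 configuration in one operation. The resulting cyclohexadiene cis-diol then directs dihydroxylation and hydrogenation to the all-cis ring, which is extended by two Wittig reactions and an aldol condensation with the methoxypyrone.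

Key step: step 6

Remark: 1, 18, 20, 22 and 23 are taken as catalogue compounds. Lactol 7 (anomeric carbon) and aldol 27 (two new centres) are mixtures whose extra centres are erased in the next step.

Step 1
Reactants: 1 4-hydroxy-3,6-dimethyl-2H-pyran-2-one
Product: 2 3,6-dimethyl-2-oxo-2H-pyran-4-yl trifluoromethanesulfonate
Conditions: Tf2O, Et3N, CH2Cl2, −78 → 0 °C
Reagents that add atoms: triflic anhydride, O=S(=O)(OS(=O)(=O)C(F)(F)F)C(F)(F)F
Why: O-sulfonylation of the acidic vinylogous-acid hydroxyl should give the enol triflate cleanly (enol triflate formation).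

Step 2
Reactants: 2 3,6-dimethyl-2-oxo-2H-pyran-4-yl trifluoromethanesulfonate
Product: 3 methyl 3,6-dimethyl-2-oxo-2H-pyran-4-carboxylate
Conditions: CO (1 atm), MeOH, Pd(OAc)2 (5 mol %), dppp, Et3N, DMF, 25–40 °C
Reagents that add atoms: carbon monoxide, [C-]#[O+]; methanol, CO
Why: Oxidative addition of zerovalent palladium to the enol triflate, CO insertion and methanolysis (palladium-catalysed alkoxycarbonylation) should give the ester; the low temperature limits direct displacement of triflate by methanol.

Step 3
Reactants: 4 (S)-lactic acid; 5 4-methoxybenzaldehyde dimethyl acetal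
Product: 6 (2S,5S)-2-(4-methoxyphenyl)-5-methyl-1,3-dioxolan-4-one
Conditions: BF3·OEt2, Et2O, −20 °C → rt; crystallisation of the cis isomer
Reagents that add atoms: none
Why: Acetalisation of the α-hydroxy acid to the dioxolanone should favour the cis isomer, so the lactate centre fixes the configuration of the new acetal carbon; crystallisation should remove the trans isomer.

Step 4
Reactants: 6 (2S,5S)-2-(4-methoxyphenyl)-5-methyl-1,3-dioxolan-4-one
Product: 7 (2S,5S)-2-(4-methoxyphenyl)-5-methyl-1,3-dioxolan-4-ol
Conditions: diisobutylaluminium hydride (1.1 equiv), CH2Cl2, −78 °C; aqueous potassium sodium tartrate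
Reagents that add atoms: none
Why: Partial reduction of the lactone should stop at the lactol because the aluminium hemiacetal is stable at −78 °C; the acetal carbon is not touched.

Step 5
Reactants: 7 (2S,5S)-2-(4-methoxyphenyl)-5-methyl-1,3-dioxolan-4-ol
Product: 9 (R)-2-(4-methoxyphenyl)-4-methyl-1,3-dioxole, via lactol mesylate 8 (not isolated)
Conditions: MsCl, Et3N (4 equiv), CH2Cl2, −20 → 40 °C
Reagents that add atoms: none
Why: The anomeric mesylate should ionise and lose the adjacent proton (glycal-type elimination) to give the enediol acetal; the former lactate carbon becomes sp2 and the acetal carbon remains as the only stereocentre, kept intact by the excess amine.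

Step 6
Reactants: 3 methyl 3,6-dimethyl-2-oxo-2H-pyran-4-carboxylate; 9 (R)-2-(4-methoxyphenyl)-4-methyl-1,3-dioxole
Product: 11 methyl (2R,3aR,7aS)-2-(4-methoxyphenyl)-3a,4,7-trimethyl-3a,7a-dihydro-1,3-benzodioxole-5-carboxylate, via bridged lactone cycloadduct 10 (not isolated)
Conditions: 9 (2 equiv), K2CO3 (solid, acid scavenger), toluene, 110 °C, sealed tube
Reagents that add atoms: none
Why: Inverse-electron-demand Diels–Alder reaction of the electron-poor 2-pyrone (diene C3=C4–C5=C6 of 3, which become ring C2, C1, C6, C5) with the electron-rich enediol ether 9 gives bridged lactone 10, which loses CO2 by retro-[4+2] reaction; the closest known reaction type is the cycloaddition–decarboxylation of 2-pyrone esters with enol ethers and 1,3-dioxoles. The six-membered carbocycle is closed by a concerted suprafacial [4+2] cycloaddition and the bridging lactone ring is then opened by cycloreversion, so endo and exo adducts converge on the same diene. The quaternary C3a and the C7a stereocentres are cis because the enediol is locked in the dioxole ring, and their absolute sense comes from approach of the pyrone anti to the 4-methoxyphenyl group on the acetal carbon of 9. The step needs regioselectivity (unsubstituted dioxole carbon to pyrone C6): the pyrone LUMO is largest at C6, vinylogous to the lactone carbonyl, the ester at C4 sits on another large-coefficient atom and lowers the LUMO without reversing this polarisation, and the dioxole HOMO is largest and least hindered at its CH carbon. The product diene is electron-poor and substituted at both termini, so a second cycloaddition is not expected, and 110 °C is kept as the ceiling to avoid a 1,5-hydrogen shift.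

Step 7
Reactants: 11 methyl (2R,3aR,7aS)-2-(4-methoxyphenyl)-3a,4,7-trimethyl-3a,7a-dihydro-1,3-benzodioxole-5-carboxylate
Product: 12 methyl (3R,4S)-3,4-dihydroxy-2,3,5-trimethylcyclohexa-1,5-diene-1-carboxylate
Conditions: AcOH/THF/H2O (3:1:1), 20 °C; NaHCO3 work-up
Reagents that add atoms: none
Why: Hydrolysis of the 4-methoxybenzylidene acetal should be much faster than ionisation of the ester-deactivated, β-hydroxylated allylic alcohols, so the cis-diol is freed without aromatisation (acetal hydrolysis).

Step 8
Reactants: 12 methyl (3R,4S)-3,4-dihydroxy-2,3,5-trimethylcyclohexa-1,5-diene-1-carboxylate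
Product: 14 methyl (3R,4R,5S,6S)-3,4,5,6-tetrahydroxy-2,3,5-trimethylcyclohex-1-ene-1-carboxylate, via osmate ester 13 (not isolated)
Conditions: OsO4 (1.05 equiv), TMEDA (1.1 equiv), CH2Cl2, −78 °C; then aqueous Na2SO3, THF, 60 °C
Reagents that add atoms: osmium tetroxide, O=[Os](=O)(=O)=O
Why: Hydrogen-bond-directed dihydroxylation should deliver the OsO4·TMEDA complex to the C5=C6 alkene on the face of the allylic C4 hydroxyl, setting C5 and C6 cis to the existing diol; the tetrasubstituted, electron-poor enoate alkene should not react.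

Step 9
Reactants: 14 methyl (3R,4R,5S,6S)-3,4,5,6-tetrahydroxy-2,3,5-trimethylcyclohex-1-ene-1-carboxylate
Product: 15 methyl (1R,2S,3R,4R,5S,6S)-3,4,5,6-tetrahydroxy-2,3,5-trimethylcyclohexane-1-carboxylate
Conditions: H2 (1–20 bar), [Ir(cod)(PCy3)(py)]PF6 (10 mol %), CH2Cl2, rt
Reagents that add atoms: none
Why: Hydroxyl-directed hydrogenation should add both hydrogens to C1 and C2 from the face of the allylic C3 and C6 hydroxyls, placing the ester and the C2 methyl on the face opposite to all four oxygens.

Step 10
Reactants: 15 methyl (1R,2S,3R,4R,5S,6S)-3,4,5,6-tetrahydroxy-2,3,5-trimethylcyclohexane-1-carboxylate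
Product: 16 3,4:5,6-di-O-isopropylidene derivative of 15
Conditions: 2,2-dimethoxypropane, camphor-10-sulfonic acid (cat.), acetone, rt
Reagents that add atoms: 2,2-dimethoxypropane, COC(C)(C)OC
Why: The two cis-1,2-diol pairs (C3/C4 and C5/C6) should close to two cis-fused dioxolanes under thermodynamic ketalisation.

Step 11
Reactants: 16 3,4:5,6-di-O-isopropylidene derivative of 15
Product: 17 bis-acetonide aldehyde (C1 formyl)
Conditions: diisobutylaluminium hydride (1.05 equiv), CH2Cl2, −78 °C; MeOH quench, aqueous potassium sodium tartrate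
Reagents that add atoms: none
Why: Partial reduction of the hindered ester should stop at the aldehyde because the tetrahedral aluminium intermediate is stabilised by the neighbouring acetonide oxygen; the cold, non-basic work-up keeps C1 from epimerising.

Step 12
Reactants: 17 bis-acetonide aldehyde; 18 2-(triphenylphosphoranylidene)propanal
Product: 19 (E)-2-methyl-3-(ring)prop-2-enal (bis-acetonide enal)
Conditions: toluene, 90 °C
Reagents that add atoms: none
Why: Wittig olefination with the stabilised ylide should give the (E)-trisubstituted enal under neutral conditions that tolerate the α-stereocentre and β-alkoxy group.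

Step 13
Reactants: 19 bis-acetonide enal; 20 (triphenylphosphoranylidene)acetaldehyde
Product: 21 (2E,4E)-4-methyl-5-(ring)penta-2,4-dienal (bis-acetonide dienal)
Conditions: 20 (1.2 equiv), toluene, 80 °C
Reagents that add atoms: none
Why: Wittig two-carbon homologation with the stabilised formyl ylide should give the (E)-disubstituted alkene; limiting the ylide restrains a second homologation.

Step 14
Reactants: 22 ethyl 2-methyl-3-oxopentanoate; 23 N-methoxy-N-methylpropanamide
Product: 24 ethyl 2,4-dimethyl-3,5-dioxoheptanoate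
Conditions: NaH, THF, 0 °C; n-BuLi, −20 °C; then 23, −78 → 0 °C; aqueous HCl
Reagents that add atoms: none
Why: The β-keto ester dianion should be acylated at its more reactive γ-carbon, and the N-methoxy-N-methylamide stops at the ketone (dianion γ-acylation).

Step 15
Reactants: 24 ethyl 2,4-dimethyl-3,5-dioxoheptanoate
Product: 25 6-ethyl-4-hydroxy-3,5-dimethyl-2H-pyran-2-one
Conditions: DBU, toluene, 110 °C
Reagents that add atoms: none
Why: The enol oxygen of the terminal ketone should attack the ester (enol lactonisation) to give the 4-hydroxy-2-pyrone.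

Step 16
Reactants: 25 6-ethyl-4-hydroxy-3,5-dimethyl-2H-pyran-2-one
Product: 26 2-ethyl-6-methoxy-3,5-dimethyl-4H-pyran-4-one
Conditions: MeOTf, CH2Cl2, rt; aqueous NaHCO3
Reagents that add atoms: methyl trifluoromethanesulfonate, COS(=O)(=O)C(F)(F)F
Why: Methylation of the neutral hydroxypyrone by the hard electrophile should occur at the lactone carbonyl oxygen, and loss of the hydroxyl proton then gives the α-methoxy-γ-pyrone (O-alkylation).

Step 17
Reactants: 26 2-ethyl-6-methoxy-3,5-dimethyl-4H-pyran-4-one; 21 bis-acetonide dienal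
Product: 27 aldol adduct (pyrone–CH(Me)–CH(OH)–dienyl–ring)
Conditions: LiN(SiMe3)2, THF, −78 °C; then 21; aqueous NH4Cl
Reagents that add atoms: none
Why: The ethyl CH2 is the vinylogous α-position of the pyrone and should be deprotonated selectively; the lithium dienolate should add 1,2 to the dienal (aldol addition), the two new centres being formed without control.

Step 18
Reactants: 27 aldol adduct
Product: 29 bis-acetonide of the all-E tetraene pyrone, via allylic mesylate 28 (not isolated)
Conditions: MsCl, Et3N, CH2Cl2, 0 °C; then DBU, rt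
Reagents that add atoms: none
Why: Mesylation and E1cB elimination through the acidic pyrone γ-hydrogen should give the conjugated (E)-trisubstituted alkene, the isomer with the pyrone trans to the chain being thermodynamically favoured.

Step 19
Reactants: 29 bis-acetonide of the all-E tetraene pyrone
Product: 30 tetraol (3,4,5,6-tetrahydroxy ring with complete side chain)
Conditions: AcOH/H2O (4:1), 40 °C
Reagents that add atoms: none
Why: Mild acid hydrolysis should remove both strained cis-fused acetonides without touching the methoxypyrone or the polyene (ketal hydrolysis).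

Step 20
Reactants: 30 tetraol
Product: 31 Amaurone B
Conditions: Ac2O, pyridine, DMAP (cat.), CH2Cl2, rt
Reagents that add atoms: acetic anhydride, CC(=O)OC(C)=O
Why: Acylation should take place only at the two secondary hydroxyls (C4, C6); the tertiary C3 and C5 hydroxyls should be inert under these conditions (selective esterification).

Compound list
1 | 4-hydroxy-3,6-dimethyl-2H-pyran-2-one | Cc1cc(O)c(C)c(=O)o1 | starting material
2 | 3,6-dimethyl-2-oxo-2H-pyran-4-yl trifluoromethanesulfonate | Cc1cc(OS(=O)(=O)C(F)(F)F)c(C)c(=O)o1 | intermediate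
3 | methyl 3,6-dimethyl-2-oxo-2H-pyran-4-carboxylate | COC(=O)c1cc(C)oc(=O)c1C | intermediate
4 | (S)-lactic acid | C[C@H](O)C(=O)O | starting material
5 | 4-methoxybenzaldehyde dimethyl acetal | COc1ccc(C(OC)OC)cc1 | starting material
6 | (2S,5S)-2-(4-methoxyphenyl)-5-methyl-1,3-dioxolan-4-one | C[C@@H]1O[C@H](c2ccc(OC)cc2)OC1=O | intermediate
7 | (2S,5S)-2-(4-methoxyphenyl)-5-methyl-1,3-dioxolan-4-ol (anomeric mixture) | C[C@@H]1O[C@H](c2ccc(OC)cc2)OC1O | intermediate
8 | (2S,5S)-2-(4-methoxyphenyl)-5-methyl-1,3-dioxolan-4-yl methanesulfonate | C[C@@H]1O[C@H](c2ccc(OC)cc2)OC1OS(C)(=O)=O | intermediate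
9 | (R)-2-(4-methoxyphenyl)-4-methyl-1,3-dioxole | CC1=CO[C@@H](c2ccc(OC)cc2)O1 | intermediate
10 | bridged lactone cycloadduct of 3 and 9 (endo isomer drawn) | COC(=O)C1=C[C@@]2(C)OC(=O)[C@]1(C)[C@@]3(C)O[C@H](c4ccc(OC)cc4)O[C@@H]23 | intermediate
11 | methyl (2R,3aR,7aS)-2-(4-methoxyphenyl)-3a,4,7-trimethyl-3a,7a-dihydro-1,3-benzodioxole-5-carboxylate | COC(=O)C1=C(C)[C@@]2(C)O[C@H](c3ccc(OC)cc3)O[C@H]2C(C)=C1 | intermediate
12 | methyl (3R,4S)-3,4-dihydroxy-2,3,5-trimethylcyclohexa-1,5-diene-1-carboxylate | COC(=O)C1=C(C)[C@@](C)(O)[C@@H](O)C(C)=C1 | intermediate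
13 | cyclic C5/C6 osmate ester of 12 (hexavalent osmium glycolate), TMEDA complex | COC(=O)C1=C(C)[C@@](C)(O)[C@@H](O)[C@@]2(C)O[Os](=O)(=O)O[C@@H]12.CN(C)CCN(C)C | intermediate
14 | methyl (3R,4R,5S,6S)-3,4,5,6-tetrahydroxy-2,3,5-trimethylcyclohex-1-ene-1-carboxylate | COC(=O)C1=C(C)[C@@](C)(O)[C@@H](O)[C@@](C)(O)[C@H]1O | intermediate
15 | methyl (1R,2S,3R,4R,5S,6S)-3,4,5,6-tetrahydroxy-2,3,5-trimethylcyclohexane-1-carboxylate | COC(=O)[C@@H]1[C@H](C)[C@@](C)(O)[C@@H](O)[C@@](C)(O)[C@H]1O | intermediate
16 | 3,4:5,6-di-O-isopropylidene derivative of 15 | COC(=O)[C@@H]1[C@H](C)[C@@]3(C)OC(C)(C)O[C@H]3[C@@]4(C)OC(C)(C)O[C@@H]14 | intermediate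
17 | bis-acetonide aldehyde | O=C[C@@H]1[C@H](C)[C@@]3(C)OC(C)(C)O[C@H]3[C@@]4(C)OC(C)(C)O[C@@H]14 | intermediate
18 | 2-(triphenylphosphoranylidene)propanal | CC(C=O)=P(c1ccccc1)(c1ccccc1)c1ccccc1 | starting material
19 | bis-acetonide (E)-enal | O=C/C(C)=C/[C@@H]1[C@H](C)[C@@]3(C)OC(C)(C)O[C@H]3[C@@]4(C)OC(C)(C)O[C@@H]14 | intermediate
20 | (triphenylphosphoranylidene)acetaldehyde | O=CC=P(c1ccccc1)(c1ccccc1)c1ccccc1 | starting material
21 | bis-acetonide (2E,4E)-dienal | O=C/C=C/C(C)=C/[C@@H]1[C@H](C)[C@@]3(C)OC(C)(C)O[C@H]3[C@@]4(C)OC(C)(C)O[C@@H]14 | intermediate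
22 | ethyl 2-methyl-3-oxopentanoate | CCOC(=O)C(C)C(=O)CC | starting material
23 | N-methoxy-N-methylpropanamide | CCC(=O)N(C)OC | starting material
24 | ethyl 2,4-dimethyl-3,5-dioxoheptanoate | CCOC(=O)C(C)C(=O)C(C)C(=O)CC | intermediate
25 | 6-ethyl-4-hydroxy-3,5-dimethyl-2H-pyran-2-one | CCc1oc(=O)c(C)c(O)c1C | intermediate
26 | 2-ethyl-6-methoxy-3,5-dimethyl-4H-pyran-4-one | CCc1oc(OC)c(C)c(=O)c1C | intermediate
27 | aldol adduct of 26 and 21 (mixture at the two new centres) | COc1oc(C(C)C(O)/C=C/C(C)=C/[C@@H]2[C@H](C)[C@@]3(C)OC(C)(C)O[C@H]3[C@@]4(C)OC(C)(C)O[C@@H]24)c(C)c(=O)c1C | intermediate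
28 | allylic mesylate of 27 | COc1oc(C(C)C(OS(C)(=O)=O)/C=C/C(C)=C/[C@@H]2[C@H](C)[C@@]3(C)OC(C)(C)O[C@H]3[C@@]4(C)OC(C)(C)O[C@@H]24)c(C)c(=O)c1C | intermediate
29 | bis-acetonide of the all-E tetraene pyrone | COc1oc(/C(C)=C/C=C/C(C)=C/[C@@H]2[C@H](C)[C@@]3(C)OC(C)(C)O[C@H]3[C@@]4(C)OC(C)(C)O[C@@H]24)c(C)c(=O)c1C | intermediate
30 | tetraol (de-acetyl Amaurone B) | COc1oc(/C(C)=C/C=C/C(C)=C/[C@@H]2[C@H](C)[C@@](C)(O)[C@@H](O)[C@@](C)(O)[C@H]2O)c(C)c(=O)c1C | intermediate
31 | Amaurone B | COc1oc(/C(C)=C/C=C/C(C)=C/[C@@H]2[C@H](C)[C@@](C)(O)[C@@H](OC(C)=O)[C@@](C)(O)[C@H]2OC(C)=O)c(C)c(=O)c1C | target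

Total step count: 20. Longest linear sequence: 15 steps (steps 3–13 and 17–20, from (S)-lactic acid).

Steps most likely to fail

Step 6. The two termini may pair the wrong way round if the C4 ester competes with the lactone carbonyl in polarising the diene. The 4-methoxyphenyl group may also shield one dioxole face incompletely, and prolonged heating may trigger a 1,5-hydrogen shift. The fallback sets out from triflate 2 and dioxole 9 and moves the carbonylation behind the cycloaddition, so that only the lactone polarises the diene. Heating 2 with 9 (toluene, 110 °C) should give the bridged lactone triflate F1, which loses CO2 to the dienyl triflate acetal F2. Palladium-catalysed methoxycarbonylation of F2 (Pd(OAc)2, dppp, CO, MeOH, Et3N) then gives 11, where the route is rejoined.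

Step 7. Acid may ionise the allylic C4 or C3 hydroxyl of the freed dienediol faster than expected, leading to epimerisation or rearrangement and aromatisation. The fallback sets out from 11 and keeps the acetal until the ring is saturated. Woodward cis-hydroxylation (I2, AgOAc, AcOH; then wet AcOH) attacks C5=C6 with iodine on the face away from the acetal and acetate on the acetal face, giving the trans-iodo acetate F3. Acetoxonium displacement of iodide then puts both new oxygens syn to the acetal oxygens in the hydroxy acetate F4. Hydrogenation with [Ir(cod)(PCy3)(py)]PF6, directed by the tertiary C5 hydroxyl, gives the saturated hydroxy acetate acetal F5. HCl in MeOH removes acetal and acetate at this acid-stable stage and returns to 15.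

Step 9. The iridium catalyst may fail to reduce the tetrasubstituted, electron-poor enoate, or hydrogen may add without the directing effect and from the wrong face. The fallback sets out from 14 and changes the substrate class to an allylic alcohol. LiAlH4 reduction gives the allylic alcohol pentaol F6, a far better substrate for directed hydrogenation, which should give the saturated pentaol F7 with the same facial sense. Ketalisation (2,2-dimethoxypropane, camphor-10-sulfonic acid) gives the bis-acetonide primary alcohol F8, and Dess–Martin periodinane oxidation returns to aldehyde 17.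

Further compounds
F1 | step 6 | bridged lactone triflate cycloadduct of 2 and 9 (not isolated) | FC(F)(F)S(=O)(=O)OC1=C[C@@]2(C)OC(=O)[C@]1(C)[C@@]3(C)O[C@H](c4ccc(OC)cc4)O[C@@H]23
F2 | step 6 | dienyl triflate acetal (5-triflyloxy analogue of 11) | FC(F)(F)S(=O)(=O)OC1=C(C)[C@@]2(C)O[C@H](c3ccc(OC)cc3)O[C@H]2C(C)=C1
F3 | step 7 | trans-iodo acetate of 11 (C5 acetate, C6 iodide; not isolated) | COC(=O)C1=C(C)[C@@]2(C)O[C@H](c3ccc(OC)cc3)O[C@H]2[C@@](C)(OC(C)=O)[C@@H]1I
F4 | step 7 | hydroxy acetate acetal (C5 hydroxyl, C6 acetate, enoate) | COC(=O)C1=C(C)[C@@]2(C)O[C@H](c3ccc(OC)cc3)O[C@H]2[C@@](C)(O)[C@H]1OC(C)=O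
F5 | step 7 | saturated hydroxy acetate acetal | COC(=O)[C@@H]1[C@H](C)[C@@]2(C)O[C@H](c3ccc(OC)cc3)O[C@H]2[C@@](C)(O)[C@H]1OC(C)=O
F6 | step 9 | allylic alcohol pentaol | OCC1=C(C)[C@@](C)(O)[C@@H](O)[C@@](C)(O)[C@H]1O
F7 | step 9 | saturated pentaol | OC[C@@H]1[C@H](C)[C@@](C)(O)[C@@H](O)[C@@](C)(O)[C@H]1O
F8 | step 9 | bis-acetonide primary alcohol | OC[C@@H]1[C@H](C)[C@@]3(C)OC(C)(C)O[C@H]3[C@@]4(C)OC(C)(C)O[C@@H]14
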